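The route rests on cutting the bond between the methine C2 (which carries the acyloxymethyl carbon C3) and the allylic CH2 C4 of the 3,4-dimethoxycinnamyl arm. C2 sits next to the carbinol C1 bearing the 4-methoxyphenyl ring, so it is the α-carbon of a β-hydroxy ester and C4 is an allylic electrophile. Alkylating the dilithium alkoxide–enolate of methyl (S)-3-hydroxy-3-(4-methoxyphenyl)propanoate with (E)-3,4-dimethoxycinnamyl bromide should join both aryl halves and set C2 anti to the C1 oxygen in one operation; no ring is formed. Reduction, primary-selective Mitsunobu esterification with the O-silylated (Z)-2-(hydroxymethyl)but-2-enoic acid and desilylation complete the route.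

Key step: step 4

Assumption: the cinnamyl fragment is bought as methyl (E)-3,4-dimethoxycinnamate (the free acid would add one esterification); the target is S at carbinol C1 and S at C2 (the anti pair), which reads (2R,3S) at the ester stage only because CO2Me outranks the carbinol carbon.

Step 1
Reactants: 1 methyl 3-(4-methoxyphenyl)-3-oxopropanoate
Product: 2 methyl (S)-3-hydroxy-3-(4-methoxyphenyl)propanoate
Conditions: [RuCl(p-cymene)((R)-SEGPHOS)]Cl (0.5 mol %), H2 (30 bar), MeOH, 50 °C
Reagents that add atoms: none
Why: Noyori asymmetric hydrogenation of a β-keto ester, in which the ester carbonyl chelates ruthenium and the (R)-diphosphine (the hand that gives (R)-3-hydroxybutanoate from acetoacetate) delivers hydride to the face that gives the (S)-aryl carbinol, the descriptor differing only because aryl outranks CH2CO2Me.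

Step 2
Reactants: 3 methyl (E)-3-(3,4-dimethoxyphenyl)prop-2-enoate
Product: 4 (E)-3-(3,4-dimethoxyphenyl)prop-2-en-1-ol
Conditions: i-Bu2AlH (2.3 equiv), CH2Cl2, −78 → 0 °C; aq potassium sodium tartrate work-up
Reagents that add atoms: none
Why: 1,2-reduction of an α,β-unsaturated ester with DIBAL-H should give the allylic alcohol without touching the E-alkene.

Step 3
Reactants: 4 (E)-3-(3,4-dimethoxyphenyl)prop-2-en-1-ol
Product: 5 (E)-3,4-dimethoxycinnamyl bromide, i.e. (E)-4-(3-bromoprop-1-enyl)-1,2-dimethoxybenzene
Conditions: PBr3 (0.4 equiv), Et2O, 0 °C, dark; used at once without chromatography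
Reagents that add atoms: phosphorus tribromide, BrP(Br)Br
Why: bromination of a primary allylic alcohol through its phosphite ester, where conjugation with the aryl ring keeps bromine on the primary terminus and the E geometry intact.

Step 4
Reactants: 2 methyl (S)-3-hydroxy-3-(4-methoxyphenyl)propanoate; 5 (E)-3,4-dimethoxycinnamyl bromide
Product: 7 methyl (2R,3S)-2-[(E)-3-(3,4-dimethoxyphenyl)prop-2-enyl]-3-hydroxy-3-(4-methoxyphenyl)propanoate, via dilithium alkoxide–enolate 6 (not isolated)
Conditions: LiN(i-Pr)2 (2.2 equiv), THF, −78 → −30 °C; then 5 (1.3 equiv), DMPU, −78 → −25 °C; AcOH quench at −78 °C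
Reagents that add atoms: none
Why: Fráter–Seebach alkylation: two equivalents of amide base remove the hydroxyl proton and one α-proton of 2, and the dianion 6 is held as a six-membered lithium chelate spanning the alkoxide and enolate oxygens, which fixes the enolate geometry. The enolate carbon (C2 of the target) displaces bromide from the primary carbon of 5 by direct SN2 substitution; the closest known reaction type is the anti-selective alkylation of β-hydroxy ester dianions with allylic halides. No ring is closed, so no mode of closure applies. The new stereocentre C2 is controlled by the existing carbinol centre C1: the electrophile enters the chelate face opposite the 4-methoxyphenyl group, which should give the anti (2R,3S) arrangement the target requires. The step needs anti diastereoselection, C- over O-alkylation and SN2 over SN2′ attack; the chelate secures the first two, and retention of styrene conjugation at an unhindered primary terminus secures the third. The alkoxide also blocks β-elimination, and a reactive allylic bromide at low temperature should let alkylation outrun retro-aldol cleavage.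

Step 5
Reactants: 7 methyl (2R,3S)-2-[(E)-3-(3,4-dimethoxyphenyl)prop-2-enyl]-3-hydroxy-3-(4-methoxyphenyl)propanoate
Product: 8 (1S,2S)-2-[(E)-3-(3,4-dimethoxyphenyl)prop-2-enyl]-1-(4-methoxyphenyl)propane-1,3-diol
Conditions: LiAlH4 (1.5 equiv), THF, 0 °C; aq NaOH work-up
Reagents that add atoms: none
Why: hydride reduction of the methyl ester to the primary alcohol should leave the isolated styrenyl alkene and both stereocentres untouched, the C2 descriptor changing from R to S only through the priority change.

Step 6
Reactants: 9 (E)-but-2-enal (crotonaldehyde)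
Product: 10 (Z)-2-iodobut-2-enal
Conditions: I2 (1.5 equiv), K2CO3 (1.2 equiv), DMAP (0.2 equiv), THF/H2O (1:1), rt; used crude
Reagents that add atoms: iodine, II
Why: α-iodination of an enal by amine conjugate addition, iodination of the enolate and E1cB loss of the amine (a Morita–Baylis–Hillman-type addition–elimination), which should give the isomer with methyl trans to the formyl group and cis to iodine.

Step 7
Reactants: 10 (Z)-2-iodobut-2-enal
Product: 11 (Z)-2-iodobut-2-en-1-ol
Conditions: NaBH4, CeCl3·7H2O, MeOH, 0 °C
Reagents that add atoms: none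
Why: Luche reduction should give clean 1,2-reduction of the enal and leave the vinyl iodide and the alkene geometry intact.

Step 8
Reactants: 11 (Z)-2-iodobut-2-en-1-ol
Product: 12 tert-butyl{[(Z)-2-iodobut-2-enyl]oxy}dimethylsilane
Conditions: TBSCl (1.2 equiv), imidazole (2.0 equiv), CH2Cl2, 0 °C → rt
Reagents that add atoms: tert-butyldimethylsilyl chloride, CC(C)(C)[Si](C)(C)Cl
Why: routine imidazole-mediated silylation of a primary alcohol masks the hydroxyl that would otherwise compete as the alcohol partner in the later Mitsunobu reaction.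

Step 9
Reactants: 12 tert-butyl{[(Z)-2-iodobut-2-enyl]oxy}dimethylsilane
Product: 13 (Z)-2-{[(tert-butyldimethylsilyl)oxy]methyl}but-2-enoic acid
Conditions: PdCl2(PPh3)2 (5 mol %), CO (1 atm), K2CO3 (3 equiv), DMF/H2O (5:1), 50 °C; then aq citric acid to pH 4
Reagents that add atoms: carbon monoxide, [C-]#[O+]; water, O
Why: palladium-catalysed hydroxycarbonylation of a vinyl iodide (oxidative addition, CO insertion, hydrolysis of the acylpalladium) proceeds with retention of alkene geometry, so iodine cis to methyl becomes carboxyl cis to methyl, the required Z acid.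

Step 10
Reactants: 8 (1S,2S)-2-[(E)-3-(3,4-dimethoxyphenyl)prop-2-enyl]-1-(4-methoxyphenyl)propane-1,3-diol; 13 (Z)-2-{[(tert-butyldimethylsilyl)oxy]methyl}but-2-enoic acid
Product: 14 [(2S,3S)-2-[(E)-3-(3,4-dimethoxyphenyl)prop-2-enyl]-3-hydroxy-3-(4-methoxyphenyl)propyl] (Z)-2-{[(tert-butyldimethylsilyl)oxy]methyl}but-2-enoate
Conditions: PPh3 (1.2 equiv), DIAD (1.2 equiv), 13 (1.1 equiv), THF, −20 → 0 °C
Reagents that add atoms: none
Why: Mitsunobu esterification, in which the primary hydroxyl forms the alkoxyphosphonium ion faster than the hindered secondary benzylic one and is displaced by the carboxylate at a non-stereogenic CH2, so neither stereocentre is touched and the acid, never activated as an acyl electrophile, should keep its Z geometry.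

Step 11
Reactants: 14 [(2S,3S)-2-[(E)-3-(3,4-dimethoxyphenyl)prop-2-enyl]-3-hydroxy-3-(4-methoxyphenyl)propyl] (Z)-2-{[(tert-butyldimethylsilyl)oxy]methyl}but-2-enoate
Product: 15 [(2S,3S)-2-[(E)-3-(3,4-dimethoxyphenyl)prop-2-enyl]-3-hydroxy-3-(4-methoxyphenyl)propyl] (Z)-2-(hydroxymethyl)but-2-enoate (CNP0210582.1)
Conditions: HF·pyridine, pyridine, THF, 0 °C → rt
Reagents that add atoms: none
Why: fluoride-driven cleavage of the primary silyl ether under buffered conditions should avoid acyl migration to the free C1 hydroxyl, E/Z isomerisation of the enoate and ionisation of the 4-methoxybenzylic alcohol.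

Compound list
1 | methyl 3-(4-methoxyphenyl)-3-oxopropanoate | COC(=O)CC(=O)c1ccc(OC)cc1 | starting material
2 | methyl (S)-3-hydroxy-3-(4-methoxyphenyl)propanoate | COC(=O)C[C@H](O)c1ccc(OC)cc1 | intermediate
3 | methyl (E)-3-(3,4-dimethoxyphenyl)prop-2-enoate | COC(=O)/C=C/c1ccc(OC)c(OC)c1 | starting material
4 | (E)-3-(3,4-dimethoxyphenyl)prop-2-en-1-ol | OC/C=C/c1ccc(OC)c(OC)c1 | intermediate
5 | (E)-3,4-dimethoxycinnamyl bromide | BrC/C=C/c1ccc(OC)c(OC)c1 | intermediate
6 | dilithium alkoxide–enolate of 2 (lithium-bridged chelate, enolate O–Li cis to the carbinol carbon) | CO/C(O[Li])=C/[C@H](O[Li])c1ccc(OC)cc1 | intermediate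
7 | methyl (2R,3S)-2-[(E)-3-(3,4-dimethoxyphenyl)prop-2-enyl]-3-hydroxy-3-(4-methoxyphenyl)propanoate | COC(=O)[C@H](C/C=C/c1ccc(OC)c(OC)c1)[C@H](O)c1ccc(OC)cc1 | intermediate
8 | (1S,2S)-2-[(E)-3-(3,4-dimethoxyphenyl)prop-2-enyl]-1-(4-methoxyphenyl)propane-1,3-diol | OC[C@H](C/C=C/c1ccc(OC)c(OC)c1)[C@H](O)c1ccc(OC)cc1 | intermediate
9 | (E)-but-2-enal (crotonaldehyde) | C/C=C/C=O | starting material
10 | (Z)-2-iodobut-2-enal | C/C=C(\I)C=O | intermediate
11 | (Z)-2-iodobut-2-en-1-ol | C/C=C(\I)CO | intermediate
12 | tert-butyl{[(Z)-2-iodobut-2-enyl]oxy}dimethylsilane | C/C=C(\I)CO[Si](C)(C)C(C)(C)C | intermediate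
13 | (Z)-2-{[(tert-butyldimethylsilyl)oxy]methyl}but-2-enoic acid | C/C=C(/CO[Si](C)(C)C(C)(C)C)C(=O)O | intermediate
14 | [(2S,3S)-2-[(E)-3-(3,4-dimethoxyphenyl)prop-2-enyl]-3-hydroxy-3-(4-methoxyphenyl)propyl] (Z)-2-{[(tert-butyldimethylsilyl)oxy]methyl}but-2-enoate | C/C=C(/CO[Si](C)(C)C(C)(C)C)C(=O)OC[C@H](C/C=C/c1ccc(OC)c(OC)c1)[C@H](O)c1ccc(OC)cc1 | intermediate
15 | [(2S,3S)-2-[(E)-3-(3,4-dimethoxyphenyl)prop-2-enyl]-3-hydroxy-3-(4-methoxyphenyl)propyl] (Z)-2-(hydroxymethyl)but-2-enoate | C/C=C(/CO)C(=O)OC[C@H](C/C=C/c1ccc(OC)c(OC)c1)[C@H](O)c1ccc(OC)cc1 | target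

Total step count: 11 steps.
Longest linear sequence: 6 steps (9 → 10 → 11 → 12 → 13 → 14 → 15; the aryl branch from 1 reaches 15 in 5 steps).

Steps most likely to fail

Step 4. The dianion may fragment by retro-aldol cleavage on warming, and the labile, electron-rich allylic bromide may be lost through ionisation, SN2′ attack or reaction with excess amide base before C-alkylation is complete. Too much polar cosolvent could also loosen the chelate and erode the anti selectivity. Fallback: setting out from 2, the same dianion 6 is alkylated with allyl bromide, a stable and unhindered electrophile that can be used in excess at −78 °C. This should give methyl (2R,3S)-3-hydroxy-3-(4-methoxyphenyl)-2-(prop-2-enyl)propanoate F1 under the same chelate control. E-selective olefin cross-metathesis of F1 with 3,4-dimethoxystyrene (second-generation Hoveyda–Grubbs catalyst, CH2Cl2, 40 °C) then attaches the aryl group and returns to the route at 7.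

Step 10. Site selectivity may be poor: the 4-methoxybenzylic hydroxyl, or a cyclic phosphorane bridging both hydroxyls, may be activated, leading to substitution or ionisation at C1, elimination to a styrene or cyclic ether formation. Fallback: setting out from 8, activation is separated from substitution. Selective sulfonylation of the primary hydroxyl (TsCl, pyridine, CH2Cl2, 0 °C) should give [(2S,3S)-2-[(E)-3-(3,4-dimethoxyphenyl)prop-2-enyl]-3-hydroxy-3-(4-methoxyphenyl)propyl] 4-methylbenzenesulfonate F2. F2 is then displaced by acid 13, neutralised beforehand with Cs2CO3 (0.5 equiv), in DMF at 40–50 °C. The carboxylate again acts only as a nucleophile, so the Z geometry is kept, and the route is rejoined at 14.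

Step 9. Carbon monoxide insertion may be slow, allowing protodeiodination, and the silyl ether may be partly lost in warm aqueous base. Fallback: setting out from 11, carboxylation is done through an organolithium. Deprotonation with n-BuLi (1 equiv) and iodine–lithium exchange with t-BuLi (2 equiv) in Et2O at −78 °C should give lithium (E)-2-lithiobut-2-en-1-olate F3, whose alkoxide can neither eliminate nor transfer a silyl group. Quenching with CO2 gives (Z)-2-(hydroxymethyl)but-2-enoic acid F4 with retention of geometry. Bis-silylation (TBSCl, imidazole, DMF) gives tert-butyldimethylsilyl (Z)-2-{[(tert-butyldimethylsilyl)oxy]methyl}but-2-enoate F5, and selective cleavage of its silyl ester (K2CO3, THF/H2O, rt) returns to the route at 13.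

Further compounds
F1 | step 4 | methyl (2R,3S)-3-hydroxy-3-(4-methoxyphenyl)-2-(prop-2-enyl)propanoate | COC(=O)[C@H](CC=C)[C@H](O)c1ccc(OC)cc1
F2 | step 10 | [(2S,3S)-2-[(E)-3-(3,4-dimethoxyphenyl)prop-2-enyl]-3-hydroxy-3-(4-methoxyphenyl)propyl] 4-methylbenzenesulfonate | Cc1ccc(cc1)S(=O)(=O)OC[C@H](C/C=C/c1ccc(OC)c(OC)c1)[C@H](O)c1ccc(OC)cc1
F3 | step 9 | lithium (E)-2-lithiobut-2-en-1-olate | C/C=C(\[Li])CO[Li]
F4 | step 9 | (Z)-2-(hydroxymethyl)but-2-enoic acid | C/C=C(/CO)C(=O)O
F5 | step 9 | tert-butyldimethylsilyl (Z)-2-{[(tert-butyldimethylsilyl)oxy]methyl}but-2-enoate | C/C=C(/CO[Si](C)(C)C(C)(C)C)C(=O)O[Si](C)(C)C(C)(C)C
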